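**Assumption:** Betaethrin A has no stereocentre and no configurationally stable axis, so it is one achiral compound and no configuration has to be set. Compounds 1, 2 and 8 are taken as purchasable.

## Retrosynthetic overview

1. No ring is built. Ring B is bought as 3-bromo-2-hydroxy-5-methoxybenzaldehyde (CHO = masked OH, Br = handle for the benzylic carbon) and ring A as methyl 2,6-difluoro-4-methylbenzoate.
2. Diaryl ether C–O bond: SNAr of the ring B phenoxide on the difluoro ester. The second fluoride is then exchanged for OH.
3. Ring B hydroxyl: Baeyer–Villiger (Dakin-type) oxidation of the aldehyde, then formate cleavage.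
4. Key C–C bond, made last on the unprotected bromodiphenol: Ar–CH2OAc from the aryl bromide and an acetoxymethyl carbanion equivalent (an α-acyloxymethylstannane) by Pd/Cu-catalysed Stille coupling. This gives the target directly.

## Route

Step 1
Reactants: 1 3-bromo-2-hydroxy-5-methoxybenzaldehyde; 2 methyl 2,6-difluoro-4-methylbenzoate
Product: 3 methyl 2-(2-bromo-6-formyl-4-methoxyphenoxy)-6-fluoro-4-methylbenzoate
Conditions: 1 (1.0 equiv), 2 (2.0 equiv), Cs2CO3 (1.5 equiv), DMSO, 100 °C, N2
Reagents that add atoms: none
Why: SNAr (addition–elimination): the caesium phenoxide of 1 displaces one of the two equivalent fluorides ortho to the ester of 2, and the aryloxy group then deactivates the ring against a second substitution; no stereocentre is formed.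

Step 2
Reactants: 3 methyl 2-(2-bromo-6-formyl-4-methoxyphenoxy)-6-fluoro-4-methylbenzoate
Product: 5 methyl 2-(2-bromo-6-formyl-4-methoxyphenoxy)-6-hydroxy-4-methylbenzoate, via O-aryl acetohydroxamate 4 (not isolated)
Conditions: AcNHOH (3 equiv), K2CO3 (5 equiv), DMSO, 80 °C; then 1 M HCl work-up
Reagents that add atoms: acetohydroxamic acid, CC(=O)NO
Why: SNAr with a hydroxide surrogate: the hydroxamate oxygen displaces the remaining ester-activated fluoride and the O-aryl hydroxamate 4 fragments in a Lossen-type step to the phenoxide, under carbonate conditions that spare the aldehyde, the hindered methyl ester and the aryl bromide.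

Step 3
Reactants: 5 methyl 2-(2-bromo-6-formyl-4-methoxyphenoxy)-6-hydroxy-4-methylbenzoate
Product: 7 methyl 2-(2-bromo-6-hydroxy-4-methoxyphenoxy)-6-hydroxy-4-methylbenzoate, via aryl formate 6 (not isolated)
Conditions: mCPBA (1.5 equiv), CH2Cl2, 0 °C → rt; then Et3N, MeOH, rt
Reagents that add atoms: mCPBA (3-chloroperoxybenzoic acid), OOC(=O)c1cccc(Cl)c1
Why: Baeyer–Villiger (Dakin-type) oxidation: the aryl group bearing the ortho aryloxy donor migrates in the Criegee intermediate to give formate 6, which mild methanolysis cleaves without touching the hindered, hydrogen-bonded ring A ester.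

Step 4
Reactants: 8 (tributylstannyl)methanol
Product: 9 (tributylstannyl)methyl acetate
Conditions: Ac2O (1.2 equiv), Et3N (1.5 equiv), DMAP (5 mol%), CH2Cl2, 0 °C → rt
Reagents that add atoms: acetic anhydride, CC(=O)OC(C)=O
Why: DMAP-catalysed O-acetylation of a primary alcohol, mild enough to leave the C–Sn bond intact.

Step 5
Reactants: 7 methyl 2-(2-bromo-6-hydroxy-4-methoxyphenoxy)-6-hydroxy-4-methylbenzoate; 9 (tributylstannyl)methyl acetate
Product: 10 Betaethrin A, methyl 2-[2-(acetoxymethyl)-6-hydroxy-4-methoxyphenoxy]-6-hydroxy-4-methylbenzoate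
Conditions: 9 (2 equiv), Pd(PtBu3)2 (5 mol%), CuI (10 mol%), 1,4-dioxane, 90 °C, degassed, no base
Reagents that add atoms: none
Why: Proposed new method: Stille (Migita–Kosugi) coupling in which stannane 9 delivers AcOCH2 as a d1 carbanion equivalent (a hydroxymethyl anion), joining the electrophilic aryl C–Br carbon to a formaldehyde-level carbon that is normally also electrophilic; the electron-rich Pd(0)/PtBu3 catalyst adds oxidatively to the hindered C–Br bond, the α-acyloxymethyl group is transferred Sn→Cu→Pd in preference to butyl (carbonyl chelation and α-oxygen effect), and reductive elimination gives the benzylic acetate under neutral conditions that leave both free phenols, the methyl ester and the acetate untouched; the closest known reaction types are the Pd-catalysed hydroxymethylation of aryl bromides with (tributylstannyl)methanol and Cu-assisted Stille couplings of α-acyloxyalkylstannanes.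

## Compound list

1 | 3-bromo-2-hydroxy-5-methoxybenzaldehyde | O=Cc1cc(OC)cc(Br)c1O | starting material
2 | methyl 2,6-difluoro-4-methylbenzoate | COC(=O)c1c(F)cc(C)cc1F | starting material
3 | methyl 2-(2-bromo-6-formyl-4-methoxyphenoxy)-6-fluoro-4-methylbenzoate | COC(=O)c1c(F)cc(C)cc1Oc1c(Br)cc(OC)cc1C=O | intermediate
4 | O-aryl acetohydroxamate: methyl 2-(acetamidooxy)-6-(2-bromo-6-formyl-4-methoxyphenoxy)-4-methylbenzoate | COC(=O)c1c(ONC(C)=O)cc(C)cc1Oc1c(Br)cc(OC)cc1C=O | intermediate
5 | methyl 2-(2-bromo-6-formyl-4-methoxyphenoxy)-6-hydroxy-4-methylbenzoate | COC(=O)c1c(O)cc(C)cc1Oc1c(Br)cc(OC)cc1C=O | intermediate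
6 | aryl formate: methyl 2-[2-bromo-6-(formyloxy)-4-methoxyphenoxy]-6-hydroxy-4-methylbenzoate | COC(=O)c1c(O)cc(C)cc1Oc1c(Br)cc(OC)cc1OC=O | intermediate
7 | methyl 2-(2-bromo-6-hydroxy-4-methoxyphenoxy)-6-hydroxy-4-methylbenzoate | COC(=O)c1c(O)cc(C)cc1Oc1c(O)cc(OC)cc1Br | intermediate
8 | (tributylstannyl)methanol | CCCC[Sn](CCCC)(CCCC)CO | starting material
9 | (tributylstannyl)methyl acetate | CCCC[Sn](CCCC)(CCCC)COC(C)=O | intermediate
10 | Betaethrin A, methyl 2-[2-(acetoxymethyl)-6-hydroxy-4-methoxyphenoxy]-6-hydroxy-4-methylbenzoate (achiral) | COC(=O)c1c(O)cc(C)cc1Oc1c(O)cc(OC)cc1COC(C)=O | target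

## Step count and risk

Total step count: 5 (steps 1, 2, 3 and 5 on the main line, step 4 for the coupling partner).
Longest linear sequence: 4 steps (1 → 3 → 5 → 7 → 10).

The three steps most likely to fail:

**Step 5 (acetoxymethyl Stille coupling).** The aryl bromide is hindered and electron-rich, and transfer of an sp3 α-acyloxymethyl group from tin is the unproven part. The fallback sets out from 7 and comes back at 10. It keeps the same bond and the same carbanion-equivalent logic but separates C–C formation from acetate installation. Suzuki–Miyaura coupling of 7 with potassium (acetoxymethyl)trifluoroborate (Pd(dba)2, RuPhos, Na2CO3, dioxane/H2O, 85 °C; the acetate is lost in situ) gives the benzylic alcohol methyl 2-hydroxy-6-[2-hydroxy-6-(hydroxymethyl)-4-methoxyphenoxy]-4-methylbenzoate F1. Lipase-catalysed transesterification (Novozym 435, vinyl acetate, MTBE, 30 °C) then acetylates only the primary alcohol, not the phenols, and gives 10.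

**Step 1 (intermolecular SNAr).** The phenoxide of 1 is weakly nucleophilic (ortho CHO, ortho Br) and hindered, and the ester of 2 is only a moderate activator. The fallback sets out from 1 and comes back at 5, so it also bypasses 3 and step 2. It makes the C–O bond intramolecularly. Esterification of 1 with 2,6-dihydroxy-4-methylbenzoic acid (TFAA, toluene, rt) gives the depside 2-bromo-6-formyl-4-methoxyphenyl 2,6-dihydroxy-4-methylbenzoate F2. With K2CO3 in DMSO (rt to 50 °C) it undergoes a Smiles rearrangement: a ring A phenoxide attacks the formyl-activated ipso carbon of ring B and the carboxylate leaves. This gives 2-(2-bromo-6-formyl-4-methoxyphenoxy)-6-hydroxy-4-methylbenzoic acid F3. Chemoselective esterification of the acid (TMSCHN2, toluene/MeOH, 0 °C) gives 5.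

**Step 2 (fluoride to hydroxyl).** The ester of 3 is twisted out of plane and activates the fluoride only weakly. The hydroxamate may instead attack the formyl-activated ether carbon of ring B. The fallback sets out from 2 (with 1 as partner) and comes back at 5. It brings the oxygen in before the ether is made and unmasks it by chelation-controlled demethylation. Compound 2 with NaOMe (1.0 equiv, MeOH/THF, 0 °C to rt) gives methyl 2-fluoro-6-methoxy-4-methylbenzoate F4. SNAr with 1 (Cs2CO3, DMSO, 110 °C) gives methyl 2-(2-bromo-6-formyl-4-methoxyphenoxy)-6-methoxy-4-methylbenzoate F5. BCl3 (CH2Cl2, −78 → 0 °C) cleaves only the methyl ether ortho to the ester, leaving the ring B methoxy group, and gives 5.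

## Further compounds

F1 | step 5 | methyl 2-hydroxy-6-[2-hydroxy-6-(hydroxymethyl)-4-methoxyphenoxy]-4-methylbenzoate | COC(=O)c1c(O)cc(C)cc1Oc1c(O)cc(OC)cc1CO
F2 | step 1 | 2-bromo-6-formyl-4-methoxyphenyl 2,6-dihydroxy-4-methylbenzoate | Cc1cc(O)c(C(=O)Oc2c(Br)cc(OC)cc2C=O)c(O)c1
F3 | step 1 | 2-(2-bromo-6-formyl-4-methoxyphenoxy)-6-hydroxy-4-methylbenzoic acid | Cc1cc(O)c(C(=O)O)c(Oc2c(Br)cc(OC)cc2C=O)c1
F4 | step 2 | methyl 2-fluoro-6-methoxy-4-methylbenzoate | COC(=O)c1c(F)cc(C)cc1OC
F5 | step 2 | methyl 2-(2-bromo-6-formyl-4-methoxyphenoxy)-6-methoxy-4-methylbenzoate | COC(=O)c1c(OC)cc(C)cc1Oc1c(Br)cc(OC)cc1C=O
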